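You charge 31 mM of starting material, half as much second substrate, and catalyst at 0.200 % of the starting material, then run the same charge at each temperature below.

| setting | alpha | delta | beta | eta |
|---|---|---|---|---|
| starting material | 31 mM | 31 mM | 31 mM | 31 mM |
| second substrate | 15.5 mM | 15.5 mM | 15.5 mM | 15.5 mM |
| free catalyst | 62 µM | 62 µM | 62 µM | 62 µM |
| temperature | 90 °C | 120 °C | 105 °C | 135 °C |
| time | 6.0 s | 6.0 s | 6.0 s | 6.0 s |

- the flask that comes out highest in share of target in all that became target or side product, or "all alike" when all lie within 1.5 percentage points (alpha / delta / beta / eta / all alike)
- share of target in all that became target or side product, alpha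
- share of target in all that became target or side product, delta
- share of target in all that became target or side product, beta
- share of target in all that became target or side product, eta

- percentages count the starting material that a species holds: one side product counts as two
- target is meant together with its crystals
- solid, in amounts per volume of the solution: crystals
- at 90 °C the constants are as listed, elsewhere as the activation energies and enthalpies make them

    starting material + free catalyst ⇌ catalyst intermediate A (K1 = 1200 L mol⁻¹, k1 = 1300 L mol⁻¹ s⁻¹, Ea1 = 37.0 kJ mol⁻¹, ΔH1 = −9.00 kJ mol⁻¹)
    catalyst intermediate A → free catalyst + target (k2 = 160 s⁻¹, Ea2 = 77.0 kJ mol⁻¹)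
    second substrate + free catalyst ⇌ catalyst intermediate B (K3 = 5400 L mol⁻¹, k3 = 27000 L mol⁻¹ s⁻¹, Ea3 = 30.0 kJ mol⁻¹, ΔH3 = −43.0 kJ mol⁻¹)
    catalyst intermediate B → free catalyst + second product (k4 = 73 s⁻¹, Ea4 = 69.0 kJ mol⁻¹)
    crystals ⇌ target, rate k5*(cs5 - [target]) while solid is left; crystals form when [target] > cs5 (cs5 = 21 mM, k5 = 1.0 s⁻¹)
    starting material + target → side product (k6 = 1.1 L mol⁻¹ s⁻¹, Ea6 = 41.0 kJ mol⁻¹)
    (constants at 90 °C)

First question: what does conversion cost you? With the catalyst free, starting material becomes target at a pseudo-first-order constant a, which is the capture by free catalyst slowed by the catalyst sitting as catalyst intermediate A. In alpha, a is 0.0644 s⁻¹. The side step takes starting material at its own constant times target. Divide the two rates and starting material cancels, leaving the break-even fraction b = 1.89, the target level, as a fraction of the charge, at which the side step would match target formation, a level above the whole charge. Let X be the converted fraction. While target is small against b, side product over target, both counted in percent of the charge, comes to X/b, so ln(odds) = ln X − ln b and the share is 1/(1 + X/b).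

Second question: does heat move b? An Arrhenius factor over one span is the exponential of Ea times a fixed number, so logarithms scale with Ea. Capture therefore speeds up 3.86 times from alpha to eta, against 4.5 for the side step. With the saturation correction, b in eta is 1.93, close to the 1.89 of alpha. So between alpha and eta my reckoning leaves X to separate the shares.

Third question: how far does X get? In alpha, second substrate takes free catalyst ten times as fast as starting material does at the start, forward steps alone, so I let it go first at full turnover. That costs 3.42 s in alpha and 0.276 s in eta. The remaining time then gives X = 15.3 % in alpha and 81.4 % in eta. My shares are 92.5 % and 70.3 %, so alpha stands above eta, and with beta and delta between them in temperature, alpha is my pick.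

The forecast gives 87.1 %, 81.2 %, 75.3 % and 70.8 % for alpha, beta, delta and eta, picks alpha, and says the share “falls as temperature rises”. The simulation gives 87.6 %, 81.4 %, 75.2 % and 71.0 %, with alpha on top, and eta holds 0 % crystals. My eta figure of 70.3 % lands near its 71.0 %, but my alpha figure stands 5 percentage points above.

Now read alpha at 15 s instead of 6.0 s. Amounts and temperature are held, so b stays 1.89. Starting material stands at 40.4 %, which makes X 59.6 %, and 1/(1 + X/b) gives 76.0 %. That neighbouring flask reads 77.5 %.

(The constants are those of an exercise; no experiment stands behind them.)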